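**Retrosynthetic overview**
- The target comes from one acidolysis (three tert-butyl esters, two catechol acetonides) of a fully protected (1R,2S)-1-aryl-1,2-dihydronaphthalene-2,3-diester whose 3-ester is already the (S)-malate.
- Ring B is the only ring that is built, since both arene rings are bought as catechol acetonide. It is closed by a radical (4+2) annulation: the α-ester radical of an α-bromo-β-acetoxy-dihydrocinnamoyl malate adds to a tert-butyl cinnamate (C2–C3 bond), the benzylic radical or cation closes onto ring A (C1–C8a bond), and loss of AcOH gives C3=C4.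
- The malate C–O stereocentre comes from asymmetric hydrogenation of the enol ester made from the cinnamic acid and di-tert-butyl acetylenedicarboxylate. The malate then serves as the internal resolving handle for C1/C2.
- Both cinnamate partners come from Heck reactions of one aryl bromide, which is made by brominating catechol acetonide.

Assumption: the SMILES is read as the trans-(1R,2S) ring configuration with an (S)-malate (L-malate) unit; 1,2-dihydronaphthalene numbering (C1 aryl, C2 CO2H, C3 ester, C4 =CH) is used throughout.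

**Step 1**
Reactants: 1 2,2-dimethyl-1,3-benzodioxole (catechol acetonide)
Product: 2 5-bromo-2,2-dimethyl-1,3-benzodioxole
Conditions: NBS (1.05 equiv), MeCN, 0 °C → rt
Reagents that add atoms: N-bromosuccinimide, O=C1CCC(=O)N1Br
Why: Electrophilic aromatic bromination, in which the dioxole oxygens direct NBS to the unhindered position para to oxygen and the neutral medium leaves the ketal intact.

**Step 2**
Reactants: 2 5-bromo-2,2-dimethyl-1,3-benzodioxole; 3 acrylic acid
Product: 4 (E)-3-(2,2-dimethyl-1,3-benzodioxol-5-yl)prop-2-enoic acid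
Conditions: Pd(OAc)2 (2 mol %), P(o-tol)3 (4 mol %), Et3N, DMF, 100 °C; aq. citric acid work-up
Reagents that add atoms: none
Why: Mizoroki–Heck reaction, in which oxidative addition of the aryl bromide to zerovalent palladium, syn insertion of the acrylate and syn β-hydride elimination give only the (E)-cinnamic acid, while base and a mild acidic work-up preserve the acetonide.

**Step 3**
Reactants: 2 5-bromo-2,2-dimethyl-1,3-benzodioxole; 5 tert-butyl acrylate
Product: 6 tert-butyl (E)-3-(2,2-dimethyl-1,3-benzodioxol-5-yl)prop-2-enoate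
Conditions: Pd(OAc)2 (2 mol %), P(o-tol)3 (4 mol %), Et3N, DMF, 100 °C
Reagents that add atoms: none
Why: The same Mizoroki–Heck reaction gives the (E)-tert-butyl cinnamate that later supplies C1, C2 and the pendant aryl group.

**Step 4**
Reactants: 4 (E)-3-(2,2-dimethyl-1,3-benzodioxol-5-yl)prop-2-enoic acid; 7 di-tert-butyl but-2-ynedioate (di-tert-butyl acetylenedicarboxylate)
Product: 8 di-tert-butyl 2-{[(E)-3-(2,2-dimethyl-1,3-benzodioxol-5-yl)prop-2-enoyl]oxy}but-2-enedioate (enol ester, E/Z mixture used as such, isomer with trans ester groups drawn)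
Conditions: DABCO (10 mol %), CH2Cl2, 0 °C → rt
Reagents that add atoms: none
Why: Amine-catalysed oxa-Michael addition of a carboxylic acid to an activated alkyne (DABCO adds to 7, the zwitterion deprotonates 4, the carboxylate adds and DABCO is expelled), giving the enol ester without touching the cinnamoyl alkene and creating no stereocentre.

**Step 5**
Reactants: 8 di-tert-butyl 2-{[(E)-3-(2,2-dimethyl-1,3-benzodioxol-5-yl)prop-2-enoyl]oxy}but-2-enedioate
Product: 9 di-tert-butyl (2S)-2-{[(E)-3-(2,2-dimethyl-1,3-benzodioxol-5-yl)prop-2-enoyl]oxy}butanedioate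
Conditions: [Rh(cod)((S,S)-Et-DuPhos)]OTf (1 mol %), H2 (4 bar), CH2Cl2/MeOH, rt
Reagents that add atoms: none
Why: Chelation-controlled asymmetric hydrogenation of an enol ester (α-acyloxyacrylate type) by a cationic bisphospholane complex of monovalent rhodium, in which only the alkene that chelates through the acyl C=O is reduced (the cinnamoyl C=C is not) and the (S,S)-ligand is expected, by analogy with α-acyloxyacrylates, to set the (S)-malate centre (ee checked by chiral HPLC).

**Step 6**
Reactants: 9 di-tert-butyl (2S)-2-{[(E)-3-(2,2-dimethyl-1,3-benzodioxol-5-yl)prop-2-enoyl]oxy}butanedioate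
Product: 10 di-tert-butyl (2S)-2-{[3-acetoxy-2-bromo-3-(2,2-dimethyl-1,3-benzodioxol-5-yl)propanoyl]oxy}butanedioate (anti adducts, both diastereomers)
Conditions: NBS (1.05 equiv), NaOAc, AcOH/CH2Cl2, 0 °C → rt, dark
Reagents that add atoms: N-bromosuccinimide, O=C1CCC(=O)N1Br; acetic acid, CC(=O)O
Why: Bromoacetoxylation (cohalogenation), in which the bromonium ion of the electron-rich styrenic alkene is opened by acetic acid at the benzylic carbon to give the α-bromo-β-acetoxy ester, whose two new centres are destroyed later so their configuration does not matter.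

**Step 7**
Reactants: 10 di-tert-butyl (2S)-2-{[3-acetoxy-2-bromo-3-(2,2-dimethyl-1,3-benzodioxol-5-yl)propanoyl]oxy}butanedioate; 6 tert-butyl (E)-3-(2,2-dimethyl-1,3-benzodioxol-5-yl)prop-2-enoate
Product: 12 2-tert-butyl 3-[(2S)-1,4-di-tert-butoxy-1,4-dioxobutan-2-yl] (1R,2S)-1-(2,2-dimethyl-1,3-benzodioxol-5-yl)-6,7-(isopropylidenedioxy)-1,2-dihydronaphthalene-2,3-dicarboxylate, via tetralin acetate 11 (not isolated)
Conditions: 6 (4 equiv), fac-Ir(ppy)3 (1 mol %), 2,6-lutidine (1.5 equiv), MeCN, blue LEDs (450 nm), rt, degassed; aq. wash; then Sc(OTf)3 (10 mol %), CH2Cl2, rt; chromatographic separation of the two trans diastereomers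
Reagents that add atoms: none
Why: Proposed new method: a photoredox radical–polar crossover (4+2) annulation in which excited fac-Ir(ppy)3 reduces the C–Br bond of 10, the electrophilic α-ester radical (C3) adds to the electron-rich α-carbon of cinnamate 6 to form the C2–C3 bond and a p-alkoxybenzyl radical at C1, this radical (or the cation formed by oxidation with tetravalent iridium) closes a six-membered ring onto ring A para to oxygen (C1–C8a) with the C1 aryl and C2 ester equatorial and hence trans, and Sc(OTf)3 then ionises the benzylic acetate of 11 so that loss of the C3 proton gives the C3=C4 alkene; the closest known reaction types are the annulation of 2-benzyl-2-bromomalonates with alkenes to tetralins and atom-transfer radical addition of α-bromo esters to styrenes; the remote malate is expected to give little induction, so the two trans diastereomers (about 1:1) are separated and the (1R,2S) isomer 12 is carried on, at most half of the annulated material.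

**Step 8**
Reactants: 12 2-tert-butyl 3-[(2S)-1,4-di-tert-butoxy-1,4-dioxobutan-2-yl] (1R,2S)-1-(2,2-dimethyl-1,3-benzodioxol-5-yl)-6,7-(isopropylidenedioxy)-1,2-dihydronaphthalene-2,3-dicarboxylate
Product: 13 (1R,2S)-1-(3,4-dihydroxyphenyl)-6,7-dihydroxy-1,2-dihydronaphthalene-2,3-dicarboxylic acid 3-[(S)-1,2-dicarboxyethyl] ester (CNP0323723.1)
Conditions: TFA/H2O (9:1), 0 °C → rt; preparative reversed-phase HPLC
Reagents that add atoms: none
Why: Global acidolysis, in which the three tert-butyl esters cleave by alkyl–oxygen fission (water intercepts the tert-butyl cation) and the two catechol acetonides hydrolyse to acetone, while the secondary malate ester, the conjugated alkene and the C1/C2 centres are stable in the absence of base.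

**Compound list**
1 | 2,2-dimethyl-1,3-benzodioxole | CC1(C)Oc2ccccc2O1 | starting material
2 | 5-bromo-2,2-dimethyl-1,3-benzodioxole | CC1(C)Oc2ccc(Br)cc2O1 | intermediate
3 | acrylic acid | C=CC(=O)O | starting material
4 | (E)-3-(2,2-dimethyl-1,3-benzodioxol-5-yl)prop-2-enoic acid | CC1(C)Oc2ccc(/C=C/C(=O)O)cc2O1 | intermediate
5 | tert-butyl acrylate | C=CC(=O)OC(C)(C)C | starting material
6 | tert-butyl (E)-3-(2,2-dimethyl-1,3-benzodioxol-5-yl)prop-2-enoate | CC1(C)Oc2ccc(/C=C/C(=O)OC(C)(C)C)cc2O1 | intermediate
7 | di-tert-butyl but-2-ynedioate | CC(C)(C)OC(=O)C#CC(=O)OC(C)(C)C | starting material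
8 | di-tert-butyl 2-{[(E)-3-(2,2-dimethyl-1,3-benzodioxol-5-yl)prop-2-enoyl]oxy}but-2-enedioate (E/Z mixture, trans-diester isomer drawn) | CC1(C)Oc2ccc(/C=C/C(=O)O/C(C(=O)OC(C)(C)C)=C\C(=O)OC(C)(C)C)cc2O1 | intermediate
9 | di-tert-butyl (2S)-2-{[(E)-3-(2,2-dimethyl-1,3-benzodioxol-5-yl)prop-2-enoyl]oxy}butanedioate | CC(C)(C)OC(=O)C[C@H](OC(=O)/C=C/c1ccc2OC(C)(C)Oc2c1)C(=O)OC(C)(C)C | intermediate
10 | di-tert-butyl (2S)-2-{[3-acetoxy-2-bromo-3-(2,2-dimethyl-1,3-benzodioxol-5-yl)propanoyl]oxy}butanedioate (anti adducts, mixture at the two new centres) | CC(=O)OC(c1ccc2OC(C)(C)Oc2c1)C(Br)C(=O)O[C@@H](CC(=O)OC(C)(C)C)C(=O)OC(C)(C)C | intermediate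
11 | 2-tert-butyl 3-[(2S)-1,4-di-tert-butoxy-1,4-dioxobutan-2-yl] 4-acetoxy-1-(2,2-dimethyl-1,3-benzodioxol-5-yl)-6,7-(isopropylidenedioxy)-1,2,3,4-tetrahydronaphthalene-2,3-dicarboxylate (1,2-trans, mixture at C3/C4 and of both trans series; (1R,2S) series drawn; not isolated) | CC(=O)OC1c2cc3OC(C)(C)Oc3cc2[C@@H](c2ccc3OC(C)(C)Oc3c2)[C@H](C(=O)OC(C)(C)C)C1C(=O)O[C@@H](CC(=O)OC(C)(C)C)C(=O)OC(C)(C)C | intermediate
12 | 2-tert-butyl 3-[(2S)-1,4-di-tert-butoxy-1,4-dioxobutan-2-yl] (1R,2S)-1-(2,2-dimethyl-1,3-benzodioxol-5-yl)-6,7-(isopropylidenedioxy)-1,2-dihydronaphthalene-2,3-dicarboxylate | CC(C)(C)OC(=O)C[C@H](OC(=O)C1=Cc2cc3OC(C)(C)Oc3cc2[C@@H](c2ccc3OC(C)(C)Oc3c2)[C@@H]1C(=O)OC(C)(C)C)C(=O)OC(C)(C)C | intermediate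
13 | (1R,2S)-1-(3,4-dihydroxyphenyl)-6,7-dihydroxy-1,2-dihydronaphthalene-2,3-dicarboxylic acid 3-[(S)-1,2-dicarboxyethyl] ester | O=C(O)C[C@H](OC(=O)C1=Cc2cc(O)c(O)cc2[C@@H](c2ccc(O)c(O)c2)[C@@H]1C(=O)O)C(=O)O | target

**Step count**
Total: 8 steps. Longest linear sequence: 7 steps (steps 1, 2, 4, 5, 6, 7, 8).

**Steps most likely to fail, with fallbacks**

1. Step 7 (key annulation). The intermolecular addition of a secondary α-ester radical to a 1,2-disubstituted cinnamate is slow. Reduction and elimination of 10 back to 9 compete, and the malate gives no facial control. The fallback sets out from 10 and comes back at 11. Bromide 10 is displaced with EtOCS2K (acetone, 0 °C) to give the xanthate di-tert-butyl (2S)-2-{[3-acetoxy-3-(2,2-dimethyl-1,3-benzodioxol-5-yl)-2-(ethoxycarbonothioylsulfanyl)propanoyl]oxy}butanedioate F1. This is heated with 6 and dilauroyl peroxide (added in portions to 1.2 equiv, 1,2-dichloroethane, reflux). Degenerative xanthate transfer gives the radical a long effective lifetime for addition to 6, and the peroxide then drives the oxidative ring closure onto ring A to give 11. Compound 11 is taken on with Sc(OTf)3 to 12 as in the main route.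

2. Step 5 (asymmetric hydrogenation). The level and sense of induction for an enol ester carrying a β-alkoxycarbonyl group, used as an E/Z mixture, are not secured. The fallback sets out from 4 and comes back at 9, bypassing 8. Fumaric acid F2 is hydrated with fumarase (phosphate buffer pH 7.5, 30 °C) to (S)-malic acid F3. This is esterified with O-tert-butyl-N,N'-diisopropylisourea (CH2Cl2, rt) to di-tert-butyl (S)-malate F4. Coupling of F4 with acid 4 (EDC·HCl, catalytic DMAP, CH2Cl2, 0 °C) gives 9 with the stereocentre taken from the enzyme.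

3. Step 6 (bromoacetoxylation). Ring bromination of the electron-rich arene, or elimination of the labile benzylic acetate on handling, may erode the yield. The fallback sets out from 9 and comes back at 10. Addition of Br2 (1.0 equiv, CH2Cl2, −78 °C), which is faster at the alkene than at the ring at low temperature, gives the dibromide di-tert-butyl (2S)-2-{[2,3-dibromo-3-(2,2-dimethyl-1,3-benzodioxol-5-yl)propanoyl]oxy}butanedioate F5. AgOAc in AcOH (rt) then solvolyses only the benzylic bromide, through the p-alkoxybenzyl cation, to give 10.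

**Further compounds**
F1 | step 7 | di-tert-butyl (2S)-2-{[3-acetoxy-3-(2,2-dimethyl-1,3-benzodioxol-5-yl)-2-(ethoxycarbonothioylsulfanyl)propanoyl]oxy}butanedioate | CCOC(=S)SC(C(OC(C)=O)c1ccc2OC(C)(C)Oc2c1)C(=O)O[C@@H](CC(=O)OC(C)(C)C)C(=O)OC(C)(C)C
F2 | step 5 | fumaric acid | OC(=O)/C=C/C(=O)O
F3 | step 5 | (S)-malic acid | OC(=O)C[C@H](O)C(=O)O
F4 | step 5 | di-tert-butyl (S)-malate | CC(C)(C)OC(=O)C[C@H](O)C(=O)OC(C)(C)C
F5 | step 6 | di-tert-butyl (2S)-2-{[2,3-dibromo-3-(2,2-dimethyl-1,3-benzodioxol-5-yl)propanoyl]oxy}butanedioate | BrC(c1ccc2OC(C)(C)Oc2c1)C(Br)C(=O)O[C@@H](CC(=O)OC(C)(C)C)C(=O)OC(C)(C)C
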